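## Retrosynthetic overview

1. Target ⇐ two deprotections ⇐ seven-membered lactone (ring B) closed by lactonization of the ring A acid onto its own allylic alcohol ⇐ ester bond between ring A diol 17 (primary OH) and acid 30.
2. Both halves carry ring–CH=C(CH2OR)CO2tBu, each made by an intermolecular aldol addition of a tert-butyl 3-alkoxypropanoate lithium enolate to a ring aldehyde (8 or 21), then E1cB dehydration; these are the key C–C bonds.
3. Aldehydes 8 and 21 both come from silyl enol ether 5: formaldehyde aldol at C-2 (ring A) or enol triflate (ring C), then vinyl → CHO.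
4. 5 ⇐ (R)-cryptone 4 by trans-selective vinyl conjugate addition; 4 ⇐ isovaleraldehyde + methyl vinyl ketone by organocatalytic Michael addition and aldol condensation.
5. Ring order: cyclohexenone 4 first (it becomes ring A and ring C); ring A carbinol by methylenation/dihydroxylation; oxepinone ring B last.

Assumption: the SMILES is taken as drawn, i.e. (5aS,6R,9S,9aS) in the benzoxepinone half, (1R,6R) in the cyclohexenyl half, both enoates with the ring carbon cis to CH2O. Ring A = cyclohexane of the lactone half, ring B = oxepinone, ring C = cyclohexene of the acid half. TBS = tert-butyldimethylsilyl, TBDPS = tert-butyldiphenylsilyl, PMB = 4-methoxybenzyl.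

## Route

**Step 1**
Reactants: 1 3-methylbutanal; 2 but-3-en-2-one
Product: 4 (4R)-4-(propan-2-yl)cyclohex-2-en-1-one, via keto-aldehyde 3 (not isolated)
Conditions: (R)-2-[methoxy(diphenyl)methyl]pyrrolidine (5 mol %), ethyl 3,4-dihydroxybenzoate (20 mol %), neat, 4 °C; then LiOH (0.2 equiv), iPrOH, rt
Reagents that add atoms: none
Why: Enamine-catalysed asymmetric Michael addition, in which the (R)-prolinol ether shields one enamine face and sets the R centre (about 90–95% ee expected), followed by intramolecular aldol condensation to the cyclohexenone.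

**Step 2**
Reactants: 4 (4R)-4-(propan-2-yl)cyclohex-2-en-1-one
Product: 5 trimethyl{[(3R,4R)-3-ethenyl-4-(propan-2-yl)cyclohex-1-en-1-yl]oxy}silane
Conditions: CH2=CHMgBr, CuBr·SMe2 (10 mol %), Me3SiCl, DMPU, THF, −78 °C; Et3N, pentane work-up
Reagents that add atoms: vinylmagnesium bromide C=C[Mg]Br; chlorotrimethylsilane C[Si](C)(C)Cl
Why: Copper-catalysed conjugate (1,4-) addition delivers vinyl anti to the C-4 isopropyl group (3,4-trans), and Me3SiCl traps the enolate regiospecifically as the C1–C2 silyl enol ether.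

**Step 3**
Reactants: 5 silyl enol ether
Product: 6 (2R,3R,4R)-3-ethenyl-2-(hydroxymethyl)-4-(propan-2-yl)cyclohexan-1-one
Conditions: 37% aq. HCHO, Yb(OTf)3 (10 mol %), THF, rt
Reagents that add atoms: formaldehyde C=O
Why: Lanthanide-triflate-catalysed Mukaiyama aldol (hydroxymethylation) forms the C-2 bond anti to the neighbouring vinyl group, and this all-equatorial 2,3-trans isomer is also the thermodynamic one at the epimerisable α-centre.

**Step 4**
Reactants: 6 hydroxymethyl ketone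
Product: 7 (2R,3R,4R)-2-{[(tert-butyldimethylsilyl)oxy]methyl}-3-ethenyl-4-(propan-2-yl)cyclohexan-1-one
Conditions: TBSCl, imidazole, DMF, 0 °C → rt
Reagents that add atoms: tert-butyldimethylsilyl chloride CC(C)(C)[Si](C)(C)Cl
Why: Standard silylation of the primary alcohol under mild base blocks dehydration of the β-hydroxy ketone.

**Step 5**
Reactants: 7 TBS ether
Product: 8 (1R,2R,6R)-2-{[(tert-butyldimethylsilyl)oxy]methyl}-3-oxo-6-(propan-2-yl)cyclohexane-1-carbaldehyde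
Conditions: O3, CH2Cl2, −78 °C; then PPh3, −78 °C → rt
Reagents that add atoms: ozone [O-][O+]=O
Why: Ozonolysis with reductive work-up cleaves the only alkene present, and the new formyl group stays in the equatorial all-trans arrangement.

**Step 6**
Reactants: 9 (4-methoxyphenyl)methanol; 10 tert-butyl prop-2-enoate
Product: 11 tert-butyl 3-[(4-methoxybenzyl)oxy]propanoate
Conditions: NaH (5 mol %), THF, 0 °C → rt
Reagents that add atoms: none
Why: Base-catalysed oxa-Michael addition; the tert-butyl ester suppresses transesterification.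

**Step 7**
Reactants: 11 tert-butyl 3-[(4-methoxybenzyl)oxy]propanoate; 8 keto-aldehyde
Product: 13 tert-butyl 3-[(1R,2R,6R)-2-{[(TBS)oxy]methyl}-3-oxo-6-(propan-2-yl)cyclohexyl]-3-hydroxy-2-{[(4-methoxybenzyl)oxy]methyl}propanoate (diastereomer mixture at the two new centres), via lithium enolate 12 (not isolated)
Conditions: LiN(iPr)2, THF, −78 °C; then 8, −78 °C; aq. NH4Cl at −78 °C
Reagents that add atoms: none
Why: Crossed aldol addition of the ester lithium enolate to the aldehyde, which is far more electrophilic than the hindered ketone; the two new centres are destroyed in step 8, so their configuration is irrelevant.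

**Step 8**
Reactants: 13 aldol adduct
Product: 15 tert-butyl (2E)-3-[(1S,2R,6R)-2-{[(TBS)oxy]methyl}-3-oxo-6-(propan-2-yl)cyclohexyl]-2-{[(4-methoxybenzyl)oxy]methyl}prop-2-enoate, via mesylate 14 (not isolated)
Conditions: MsCl, Et3N, CH2Cl2, 0 °C; then DBU, 0 °C → rt
Reagents that add atoms: none
Why: Mesylation and E1cB elimination through the ester enolate give the thermodynamically preferred E-enoate (bulky ring trans to CO2tBu, cis to CH2OPMB); mesylate leaves far faster than the β′-alkoxide.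

**Step 9**
Reactants: 15 keto-enoate
Product: 16 tert-butyl (2E)-3-[(1S,2S,6R)-2-{[(TBS)oxy]methyl}-3-methylidene-6-(propan-2-yl)cyclohexyl]-2-{[(4-methoxybenzyl)oxy]methyl}prop-2-enoate
Conditions: Zn, CH2Br2, TiCl4 (reagent pre-formed in THF), CH2Cl2, 0 °C → rt
Reagents that add atoms: dibromomethane BrCBr
Why: Takai–Lombardo methylenation is non-basic and ketone-selective, so the α-centre, the β-silyloxy group and both ester functions are untouched.

**Step 10**
Reactants: 16 exocyclic alkene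
Product: 17 tert-butyl (2E)-3-[(1S,2R,3S,6R)-2-{[(TBS)oxy]methyl}-3-hydroxy-3-(hydroxymethyl)-6-(propan-2-yl)cyclohexyl]-2-{[(4-methoxybenzyl)oxy]methyl}prop-2-enoate
Conditions: OsO4 (2 mol %), NMO, acetone/H2O, rt
Reagents that add atoms: N-methylmorpholine N-oxide C[N+]1([O-])CCOCC1; water O (both delivered through catalytic osmium tetroxide O=[Os](=O)(=O)=O)
Why: Upjohn dihydroxylation touches only the electron-rich 1,1-disubstituted alkene (the hindered enoate is inert); OsO4 adds to methylenecyclohexanes from the equatorial direction, giving the equatorial tertiary OH and axial CH2OH (3S).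

**Step 11**
Reactants: 5 silyl enol ether
Product: 19 (3R,4R)-3-ethenyl-4-(propan-2-yl)cyclohex-1-en-1-yl trifluoromethanesulfonate, via lithium enolate 18 (not isolated)
Conditions: MeLi, THF, 0 °C; then PhNTf2, −78 → 0 °C
Reagents that add atoms: N-phenylbis(trifluoromethanesulfonimide) O=S(=O)(N(c1ccccc1)S(=O)(=O)C(F)(F)F)C(F)(F)F
Why: MeLi cleaves the silyl enol ether to the regiodefined lithium enolate without equilibration, and O-triflation fixes the C1=C2 double bond needed in ring C.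

**Step 12**
Reactants: 19 vinyl-substituted enol triflate
Product: 21 (3R,4R)-3-formyl-4-(propan-2-yl)cyclohex-1-en-1-yl trifluoromethanesulfonate, via diol 20 (not isolated)
Conditions: K2OsO4·2H2O (2 mol %), NaIO4, 2,6-lutidine, 1,4-dioxane/H2O, rt
Reagents that add atoms: sodium periodate [Na+].[O-]I(=O)(=O)=O; water O
Why: Lemieux–Johnson cleavage attacks the terminal vinyl group in preference to the electron-poor enol triflate alkene; the formyl centre is the stable trans epimer, and conjugative isomerisation would require an allylic triflate, so it does not occur.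

**Step 13**
Reactants: 22 tert-butyl 3-hydroxypropanoate
Product: 23 tert-butyl 3-[(tert-butyldiphenylsilyl)oxy]propanoate
Conditions: TBDPSCl, imidazole, DMF, rt
Reagents that add atoms: tert-butyldiphenylsilyl chloride CC(C)(C)[Si](Cl)(c1ccccc1)c1ccccc1
Why: Standard silylation of a primary alcohol.

**Step 14**
Reactants: 23 tert-butyl 3-[(TBDPS)oxy]propanoate; 21 aldehyde
Product: 25 tert-butyl 2-{[(TBDPS)oxy]methyl}-3-hydroxy-3-[(1R,6R)-6-(propan-2-yl)-3-{[(trifluoromethyl)sulfonyl]oxy}cyclohex-2-en-1-yl]propanoate (diastereomer mixture at the two new centres), via lithium enolate 24 (not isolated)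
Conditions: LiN(iPr)2, THF, −78 °C; then 21, −78 °C; aq. NH4Cl at −78 °C
Reagents that add atoms: none
Why: Crossed aldol addition of the ester lithium enolate to the aldehyde, which at −78 °C is much faster than attack on the triflate or α-deprotonation; the new centres are removed in step 15.

**Step 15**
Reactants: 25 aldol adduct
Product: 27 tert-butyl (2E)-2-{[(TBDPS)oxy]methyl}-3-[(1S,6R)-6-(propan-2-yl)-3-{[(trifluoromethyl)sulfonyl]oxy}cyclohex-2-en-1-yl]prop-2-enoate, via mesylate 26 (not isolated)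
Conditions: MsCl, Et3N, CH2Cl2, 0 °C; then DBU, 0 °C → rt
Reagents that add atoms: none
Why: Mesylation and E1cB elimination give the thermodynamic E-enoate (ring cis to CH2OSi); the ring stereocentre is unchanged, and its descriptor switches to S only through CIP priorities.

**Step 16**
Reactants: 27 enol triflate
Product: 28 tert-butyl (2E)-2-{[(TBDPS)oxy]methyl}-3-[(1R,6R)-3-(hydroxymethyl)-6-(propan-2-yl)cyclohex-2-en-1-yl]prop-2-enoate
Conditions: Bu3SnCH2OH, Pd(PPh3)4 (10 mol %), LiCl, 1,4-dioxane, 100 °C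
Reagents that add atoms: (tributylstannyl)methanol CCCC[Sn](CO)(CCCC)CCCC
Why: Stille cross-coupling replaces the triflate by CH2OH with the double bond held at C2=C3, leaving the tert-butyl enoate untouched.

**Step 17**
Reactants: 28 allylic alcohol
Product: 29 tert-butyl (2E)-2-{[(TBDPS)oxy]methyl}-3-[(1R,6R)-3-{[(TBDPS)oxy]methyl}-6-(propan-2-yl)cyclohex-2-en-1-yl]prop-2-enoate
Conditions: TBDPSCl, imidazole, DMF, rt
Reagents that add atoms: tert-butyldiphenylsilyl chloride CC(C)(C)[Si](Cl)(c1ccccc1)c1ccccc1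
Why: Standard silylation of the primary allylic alcohol.

**Step 18**
Reactants: 29 tert-butyl ester
Product: 30 (2E)-2-{[(TBDPS)oxy]methyl}-3-[(1R,6R)-3-{[(TBDPS)oxy]methyl}-6-(propan-2-yl)cyclohex-2-en-1-yl]prop-2-enoic acid
Conditions: CF3CO2H/CH2Cl2 (1:4), 0 °C
Reagents that add atoms: none
Why: Acidolysis of the tert-butyl ester by alkyl–oxygen cleavage works regardless of steric hindrance, and primary TBDPS ethers survive these conditions.

**Step 19**
Reactants: 30 acid; 17 ring A diol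
Product: 32 primary ester of diol 17 with acid 30, via mixed anhydride 31 (not isolated)
Conditions: 2,4,6-trichlorobenzoyl chloride, Et3N, toluene, rt; then 17, DMAP, toluene, rt → 40 °C
Reagents that add atoms: none
Why: Yamaguchi esterification acylates only the primary hydroxyl (the tertiary one is inert), and doing it while C-2 of ring A is still CH2OTBS prevents γ-lactonization of that primary alcohol onto a ring A carboxyl.

**Step 20**
Reactants: 32 coupled ester
Product: 33 ester 32 with the ring A CH2OTBS group converted to CH2OH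
Conditions: HF·pyridine, pyridine, THF, 0 °C
Reagents that add atoms: none
Why: Selective desilylation: a primary TBS ether is cleaved about two orders of magnitude faster than primary TBDPS ethers under buffered HF.

**Step 21**
Reactants: 33 primary alcohol
Product: 34 the corresponding ring A aldehyde
Conditions: Dess–Martin periodinane, NaHCO3, CH2Cl2, 0 °C → rt
Reagents that add atoms: none
Why: Buffered Dess–Martin oxidation converts the hindered primary alcohol to the aldehyde without retro-aldol or epimerisation (the equatorial CHO is the stable epimer); the tertiary OH is inert.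

**Step 22**
Reactants: 34 aldehyde
Product: 35 the corresponding ring A carboxylic acid
Conditions: NaClO2, NaH2PO4, 2-methylbut-2-ene, t-BuOH/H2O, 0 °C → rt
Reagents that add atoms: sodium chlorite [Na+].[O-]Cl=O
Why: Pinnick oxidation is mild enough for the β-hydroxy aldehyde, and the scavenger protects the alkenes and the PMB ether from HOCl.

**Step 23**
Reactants: 35 acid
Product: 36 hydroxy acid (allylic CH2OH freed on the ring A side chain)
Conditions: DDQ, CH2Cl2/aq. NaH2PO4–Na2HPO4 buffer (pH 7), 0 °C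
Reagents that add atoms: none
Why: Oxidative cleavage of the PMB ether by DDQ is orthogonal to silyl ethers, the tert-butyl ester and the alkenes.

**Step 24**
Reactants: 36 hydroxy acid
Product: 37 tert-butyl (5aS,6R,9S,9aS)-9-({[(2E)-2-{[(TBDPS)oxy]methyl}-3-[(1R,6R)-3-{[(TBDPS)oxy]methyl}-6-(propan-2-yl)cyclohex-2-en-1-yl]prop-2-enoyl]oxy}methyl)-9-hydroxy-1-oxo-6-(propan-2-yl)-1,3,5a,6,7,8,9,9a-octahydro-2-benzoxepine-4-carboxylate
Conditions: 2-methyl-6-nitrobenzoic anhydride (MNBA), DMAP, CH2Cl2 (2 mM, slow addition), rt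
Reagents that add atoms: none
Why: Shiina lactonization activates the ring A acid so that only the allylic primary OH (held close by the E-alkene on the trans-diequatorial scaffold) can close the seven-membered ring; a β-lactone with the tertiary OH would be trans-fused and does not form.

**Step 25**
Reactants: 37 lactone tert-butyl ester
Product: 38 the corresponding 2-benzoxepine-4-carboxylic acid (both TBDPS ethers still in place)
Conditions: CF3CO2H/CH2Cl2 (1:4), 0 °C
Reagents that add atoms: none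
Why: Acidolysis of the tert-butyl ester is done before desilylation so that no free allylic alcohol is exposed to acid; lactone, ester and the deactivated tertiary alcohol tolerate it.

**Step 26**
Reactants: 38 bis-TBDPS acid
Product: 39 (5aS,6R,9S,9aS)-9-hydroxy-9-({[(2E)-2-(hydroxymethyl)-3-[(1R,6R)-3-(hydroxymethyl)-6-(propan-2-yl)cyclohex-2-en-1-yl]prop-2-enoyl]oxy}methyl)-1-oxo-6-(propan-2-yl)-1,3,5a,6,7,8,9,9a-octahydro-2-benzoxepine-4-carboxylic acid (target)
Conditions: HF·pyridine, THF, 0 °C → rt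
Reagents that add atoms: none
Why: Fluoride-mediated desilylation under mildly acidic, non-nucleophilic conditions frees both primary allylic alcohols without opening or migrating the allylic lactone or the ester.

## Compound list

1 | 3-methylbutanal | CC(C)CC=O | starting material
2 | but-3-en-2-one | CC(=O)C=C | starting material
3 | (2R)-5-oxo-2-(propan-2-yl)hexanal | CC(C)[C@H](C=O)CCC(C)=O | intermediate
4 | (4R)-4-(propan-2-yl)cyclohex-2-en-1-one, (R)-cryptone | CC(C)[C@H]1CCC(=O)C=C1 | intermediate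
5 | trimethyl{[(3R,4R)-3-ethenyl-4-(propan-2-yl)cyclohex-1-en-1-yl]oxy}silane | CC(C)[C@H]1CCC(O[Si](C)(C)C)=C[C@@H]1C=C | intermediate
6 | (2R,3R,4R)-3-ethenyl-2-(hydroxymethyl)-4-(propan-2-yl)cyclohexan-1-one | CC(C)[C@H]1CCC(=O)[C@@H](CO)[C@@H]1C=C | intermediate
7 | (2R,3R,4R)-2-{[(TBS)oxy]methyl}-3-ethenyl-4-(propan-2-yl)cyclohexan-1-one | CC(C)[C@H]1CCC(=O)[C@@H](CO[Si](C)(C)C(C)(C)C)[C@@H]1C=C | intermediate
8 | (1R,2R,6R)-2-{[(TBS)oxy]methyl}-3-oxo-6-(propan-2-yl)cyclohexane-1-carbaldehyde | CC(C)[C@H]1CCC(=O)[C@@H](CO[Si](C)(C)C(C)(C)C)[C@@H]1C=O | intermediate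
9 | (4-methoxyphenyl)methanol | COc1ccc(CO)cc1 | starting material
10 | tert-butyl prop-2-enoate | C=CC(=O)OC(C)(C)C | starting material
11 | tert-butyl 3-[(4-methoxybenzyl)oxy]propanoate | COc1ccc(COCCC(=O)OC(C)(C)C)cc1 | intermediate
12 | lithium enolate of 11 | COc1ccc(COCC=C(O[Li])OC(C)(C)C)cc1 | intermediate
13 | tert-butyl 3-[(1R,2R,6R)-2-{[(TBS)oxy]methyl}-3-oxo-6-(propan-2-yl)cyclohexyl]-3-hydroxy-2-{[(4-methoxybenzyl)oxy]methyl}propanoate, epimer mixture at chain C-2/C-3 | CC(C)[C@H]1CCC(=O)[C@@H](CO[Si](C)(C)C(C)(C)C)[C@@H]1C(O)C(COCc2ccc(OC)cc2)C(=O)OC(C)(C)C | intermediate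
14 | 3-O-methanesulfonate of 13 | CC(C)[C@H]1CCC(=O)[C@@H](CO[Si](C)(C)C(C)(C)C)[C@@H]1C(OS(C)(=O)=O)C(COCc2ccc(OC)cc2)C(=O)OC(C)(C)C | intermediate
15 | tert-butyl (2E)-3-[(1S,2R,6R)-2-{[(TBS)oxy]methyl}-3-oxo-6-(propan-2-yl)cyclohexyl]-2-{[(4-methoxybenzyl)oxy]methyl}prop-2-enoate | CC(C)[C@H]1CCC(=O)[C@@H](CO[Si](C)(C)C(C)(C)C)[C@@H]1/C=C(\COCc2ccc(OC)cc2)C(=O)OC(C)(C)C | intermediate
16 | tert-butyl (2E)-3-[(1S,2S,6R)-2-{[(TBS)oxy]methyl}-3-methylidene-6-(propan-2-yl)cyclohexyl]-2-{[(4-methoxybenzyl)oxy]methyl}prop-2-enoate | CC(C)[C@H]1CCC(=C)[C@@H](CO[Si](C)(C)C(C)(C)C)[C@@H]1/C=C(\COCc2ccc(OC)cc2)C(=O)OC(C)(C)C | intermediate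
17 | tert-butyl (2E)-3-[(1S,2R,3S,6R)-2-{[(TBS)oxy]methyl}-3-hydroxy-3-(hydroxymethyl)-6-(propan-2-yl)cyclohexyl]-2-{[(4-methoxybenzyl)oxy]methyl}prop-2-enoate | CC(C)[C@H]1CC[C@@](O)(CO)[C@@H](CO[Si](C)(C)C(C)(C)C)[C@@H]1/C=C(\COCc2ccc(OC)cc2)C(=O)OC(C)(C)C | intermediate
18 | lithium (3R,4R)-3-ethenyl-4-(propan-2-yl)cyclohex-1-en-1-olate | CC(C)[C@H]1CCC(O[Li])=C[C@@H]1C=C | intermediate
19 | (3R,4R)-3-ethenyl-4-(propan-2-yl)cyclohex-1-en-1-yl trifluoromethanesulfonate | CC(C)[C@H]1CCC(OS(=O)(=O)C(F)(F)F)=C[C@@H]1C=C | intermediate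
20 | (3R,4R)-3-(1,2-dihydroxyethyl)-4-(propan-2-yl)cyclohex-1-en-1-yl trifluoromethanesulfonate, carbinol epimers | CC(C)[C@H]1CCC(OS(=O)(=O)C(F)(F)F)=C[C@@H]1C(O)CO | intermediate
21 | (3R,4R)-3-formyl-4-(propan-2-yl)cyclohex-1-en-1-yl trifluoromethanesulfonate | CC(C)[C@H]1CCC(OS(=O)(=O)C(F)(F)F)=C[C@@H]1C=O | intermediate
22 | tert-butyl 3-hydroxypropanoate | OCCC(=O)OC(C)(C)C | starting material
23 | tert-butyl 3-[(tert-butyldiphenylsilyl)oxy]propanoate | CC(C)(C)OC(=O)CCO[Si](c1ccccc1)(c1ccccc1)C(C)(C)C | intermediate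
24 | lithium enolate of 23 | CC(C)(C)OC(O[Li])=CCO[Si](c1ccccc1)(c1ccccc1)C(C)(C)C | intermediate
25 | tert-butyl 2-{[(TBDPS)oxy]methyl}-3-hydroxy-3-[(1R,6R)-6-(propan-2-yl)-3-{[(trifluoromethyl)sulfonyl]oxy}cyclohex-2-en-1-yl]propanoate, epimer mixture at chain C-2/C-3 | CC(C)[C@H]1CCC(OS(=O)(=O)C(F)(F)F)=C[C@@H]1C(O)C(CO[Si](c2ccccc2)(c2ccccc2)C(C)(C)C)C(=O)OC(C)(C)C | intermediate
26 | 3-O-methanesulfonate of 25 | CC(C)[C@H]1CCC(OS(=O)(=O)C(F)(F)F)=C[C@@H]1C(OS(C)(=O)=O)C(CO[Si](c2ccccc2)(c2ccccc2)C(C)(C)C)C(=O)OC(C)(C)C | intermediate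
27 | tert-butyl (2E)-2-{[(TBDPS)oxy]methyl}-3-[(1S,6R)-6-(propan-2-yl)-3-{[(trifluoromethyl)sulfonyl]oxy}cyclohex-2-en-1-yl]prop-2-enoate | CC(C)[C@H]1CCC(OS(=O)(=O)C(F)(F)F)=C[C@@H]1/C=C(\CO[Si](c2ccccc2)(c2ccccc2)C(C)(C)C)C(=O)OC(C)(C)C | intermediate
28 | tert-butyl (2E)-2-{[(TBDPS)oxy]methyl}-3-[(1R,6R)-3-(hydroxymethyl)-6-(propan-2-yl)cyclohex-2-en-1-yl]prop-2-enoate | CC(C)[C@H]1CCC(CO)=C[C@@H]1/C=C(\CO[Si](c2ccccc2)(c2ccccc2)C(C)(C)C)C(=O)OC(C)(C)C | intermediate
29 | tert-butyl (2E)-2-{[(TBDPS)oxy]methyl}-3-[(1R,6R)-3-{[(TBDPS)oxy]methyl}-6-(propan-2-yl)cyclohex-2-en-1-yl]prop-2-enoate | CC(C)[C@H]1CCC(CO[Si](c2ccccc2)(c2ccccc2)C(C)(C)C)=C[C@@H]1/C=C(\CO[Si](c2ccccc2)(c2ccccc2)C(C)(C)C)C(=O)OC(C)(C)C | intermediate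
30 | (2E)-2-{[(TBDPS)oxy]methyl}-3-[(1R,6R)-3-{[(TBDPS)oxy]methyl}-6-(propan-2-yl)cyclohex-2-en-1-yl]prop-2-enoic acid | CC(C)[C@H]1CCC(CO[Si](c2ccccc2)(c2ccccc2)C(C)(C)C)=C[C@@H]1/C=C(\CO[Si](c2ccccc2)(c2ccccc2)C(C)(C)C)C(=O)O | intermediate
31 | mixed anhydride of 30 with 2,4,6-trichlorobenzoic acid | CC(C)[C@H]1CCC(CO[Si](c2ccccc2)(c2ccccc2)C(C)(C)C)=C[C@@H]1/C=C(\CO[Si](c2ccccc2)(c2ccccc2)C(C)(C)C)C(=O)OC(=O)c2c(Cl)cc(Cl)cc2Cl | intermediate
32 | {(1S,2R,3S,4R)-3-[(1E)-3-tert-butoxy-2-{[(4-methoxybenzyl)oxy]methyl}-3-oxoprop-1-en-1-yl]-2-{[(TBS)oxy]methyl}-1-hydroxy-4-(propan-2-yl)cyclohexyl}methyl ester of acid 30 | CC(C)[C@H]1CC[C@@](O)(COC(=O)/C(=C/[C@H]2C=C(CO[Si](c3ccccc3)(c3ccccc3)C(C)(C)C)CC[C@@H]2C(C)C)CO[Si](c2ccccc2)(c2ccccc2)C(C)(C)C)[C@@H](CO[Si](C)(C)C(C)(C)C)[C@@H]1/C=C(\COCc2ccc(OC)cc2)C(=O)OC(C)(C)C | intermediate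
33 | ester 32 with ring A CH2OTBS replaced by CH2OH (ring A 1S,2R,3S,4R) | CC(C)[C@H]1CC[C@@](O)(COC(=O)/C(=C/[C@H]2C=C(CO[Si](c3ccccc3)(c3ccccc3)C(C)(C)C)CC[C@@H]2C(C)C)CO[Si](c2ccccc2)(c2ccccc2)C(C)(C)C)[C@@H](CO)[C@@H]1/C=C(\COCc2ccc(OC)cc2)C(=O)OC(C)(C)C | intermediate
34 | aldehyde from 33 (ring A C-2 formyl, same spatial configuration) | CC(C)[C@H]1CC[C@@](O)(COC(=O)/C(=C/[C@H]2C=C(CO[Si](c3ccccc3)(c3ccccc3)C(C)(C)C)CC[C@@H]2C(C)C)CO[Si](c2ccccc2)(c2ccccc2)C(C)(C)C)[C@@H](C=O)[C@@H]1/C=C(\COCc2ccc(OC)cc2)C(=O)OC(C)(C)C | intermediate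
35 | carboxylic acid from 34 (ring A C-2 carboxyl) | CC(C)[C@H]1CC[C@@](O)(COC(=O)/C(=C/[C@H]2C=C(CO[Si](c3ccccc3)(c3ccccc3)C(C)(C)C)CC[C@@H]2C(C)C)CO[Si](c2ccccc2)(c2ccccc2)C(C)(C)C)[C@@H](C(=O)O)[C@@H]1/C=C(\COCc2ccc(OC)cc2)C(=O)OC(C)(C)C | intermediate
36 | hydroxy acid from 35 (PMB removed; free allylic CH2OH cis to ring A on the E-enoate) | CC(C)[C@H]1CC[C@@](O)(COC(=O)/C(=C/[C@H]2C=C(CO[Si](c3ccccc3)(c3ccccc3)C(C)(C)C)CC[C@@H]2C(C)C)CO[Si](c2ccccc2)(c2ccccc2)C(C)(C)C)[C@@H](C(=O)O)[C@@H]1/C=C(\CO)C(=O)OC(C)(C)C | intermediate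
37 | tert-butyl (5aS,6R,9S,9aS)-9-({[(2E)-2-{[(TBDPS)oxy]methyl}-3-[(1R,6R)-3-{[(TBDPS)oxy]methyl}-6-(propan-2-yl)cyclohex-2-en-1-yl]prop-2-enoyl]oxy}methyl)-9-hydroxy-1-oxo-6-(propan-2-yl)-1,3,5a,6,7,8,9,9a-octahydro-2-benzoxepine-4-carboxylate | CC(C)[C@H]1CC[C@@](O)(COC(=O)/C(=C/[C@H]2C=C(CO[Si](c3ccccc3)(c3ccccc3)C(C)(C)C)CC[C@@H]2C(C)C)CO[Si](c2ccccc2)(c2ccccc2)C(C)(C)C)[C@H]2C(=O)OCC(C(=O)OC(C)(C)C)=C[C@H]12 | intermediate
38 | 4-carboxylic acid corresponding to 37 (bis-TBDPS ether) | CC(C)[C@H]1CC[C@@](O)(COC(=O)/C(=C/[C@H]2C=C(CO[Si](c3ccccc3)(c3ccccc3)C(C)(C)C)CC[C@@H]2C(C)C)CO[Si](c2ccccc2)(c2ccccc2)C(C)(C)C)[C@H]2C(=O)OCC(C(=O)O)=C[C@H]12 | intermediate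
39 | (5aS,6R,9S,9aS)-9-hydroxy-9-({[(2E)-2-(hydroxymethyl)-3-[(1R,6R)-3-(hydroxymethyl)-6-(propan-2-yl)cyclohex-2-en-1-yl]prop-2-enoyl]oxy}methyl)-1-oxo-6-(propan-2-yl)-1,3,5a,6,7,8,9,9a-octahydro-2-benzoxepine-4-carboxylic acid | CC(C)[C@H]1CC[C@@](O)(COC(=O)/C(=C/[C@H]2C=C(CO)CC[C@@H]2C(C)C)CO)[C@H]2C(=O)OCC(C(=O)O)=C[C@H]12 | target

## Step count and risks

Total: 26 steps (steps 6 and 13 are one-step preparations of the two aldol partners).
Longest linear sequence: 17 steps (1, 2, 3, 4, 5, 7, 8, 9, 10, 19–26); the acid branch (1, 2, 11, 12, 14–18, 19–26) is equally long.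

The three steps most likely to fail:

Step 10 (facial selectivity of the dihydroxylation that sets the tertiary carbinol). If OsO4 does not give a useful excess of the equatorial-OH isomer, the fallback sets out from ketone 15 and forms the same centre by C–C instead of C–O bond formation. Dimethylsulfonium methylide (Me3SI, KN(SiMe3)2, THF, −10 °C) adds axially to the carbonyl to give tert-butyl (2E)-3-[(3S,4R,5S,6R)-4-{[(TBS)oxy]methyl}-6-(propan-2-yl)-1-oxaspiro[2.5]octan-5-yl]-2-{[(4-methoxybenzyl)oxy]methyl}prop-2-enoate F1, with CH2 axial and oxygen equatorial. CsOAc with 18-crown-6 in DMF at 90 °C opens the epoxide at its CH2 terminus, with retention at the carbinol carbon, to the primary acetate of diol 17 F2. K2CO3 in MeOH then removes the acetate, and the route is rejoined at 17, bypassing steps 9 and 10.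

Step 16 (Stille hydroxymethylation of the enol triflate; butyl transfer or protodetriflation may dominate). The fallback sets out from triflate 27. Reductive carbonylation (Pd(OAc)2, dppp, CO 1 atm, Et3SiH, Et3N, DMF, 70 °C) gives the enal tert-butyl (2E)-2-{[(TBDPS)oxy]methyl}-3-[(1R,6R)-3-formyl-6-(propan-2-yl)cyclohex-2-en-1-yl]prop-2-enoate F3. Luche reduction (NaBH4, CeCl3·7H2O, MeOH, −20 °C) reduces only the aldehyde and returns to the route at 28.

Step 24 (seven-membered lactonization; dimer formation or slow closure). The fallback sets out from hydroxy acid 36 and activates the alcohol instead of the acid: a Mitsunobu cyclization (PPh3, DIAD, THF, 5 mM, 0 °C) lets the ring A carboxylate displace the allylic oxyphosphonium and comes back at lactone 37. Competing SN2′ attack at the hindered β-carbon, which would give a γ-lactone, is the point to watch. This fallback makes no new compound (F0).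

## Further compounds

F1 | step 10 | tert-butyl (2E)-3-[(3S,4R,5S,6R)-4-{[(TBS)oxy]methyl}-6-(propan-2-yl)-1-oxaspiro[2.5]octan-5-yl]-2-{[(4-methoxybenzyl)oxy]methyl}prop-2-enoate | CC(C)[C@H]1CC[C@@]2(CO2)[C@@H](CO[Si](C)(C)C(C)(C)C)[C@@H]1/C=C(\COCc3ccc(OC)cc3)C(=O)OC(C)(C)C
F2 | step 10 | primary acetate of diol 17: tert-butyl (2E)-3-[(1S,2R,3S,6R)-3-(acetoxymethyl)-2-{[(TBS)oxy]methyl}-3-hydroxy-6-(propan-2-yl)cyclohexyl]-2-{[(4-methoxybenzyl)oxy]methyl}prop-2-enoate | CC(C)[C@H]1CC[C@@](O)(COC(C)=O)[C@@H](CO[Si](C)(C)C(C)(C)C)[C@@H]1/C=C(\COCc2ccc(OC)cc2)C(=O)OC(C)(C)C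
F3 | step 16 | tert-butyl (2E)-2-{[(TBDPS)oxy]methyl}-3-[(1R,6R)-3-formyl-6-(propan-2-yl)cyclohex-2-en-1-yl]prop-2-enoate | CC(C)[C@H]1CCC(C=O)=C[C@@H]1/C=C(\CO[Si](c2ccccc2)(c2ccccc2)C(C)(C)C)C(=O)OC(C)(C)C
F0 | step 24 | none | none
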